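## Analysis of the target

The target is a 3→8''-linked biflavonoid. A 5,7,4'-trihydroxyflavanone (rings A, B and C) is joined through C3 to C8'' of a 5'',3''',4'''-trihydroxyflavone, and O7'' of the flavone carries a hydrogen sulfate. There are two stereocentres, C2 (R) and C3 (S), adjacent in ring C and trans, so that the ring-B aryl group and the flavonyl group are both equatorial. C3 lies α to the C4 ketone and is epimerisable, with trans as the thermodynamic arrangement. C2 is the centre that must be set absolutely, and it can be lost if base opens ring C to the chalcone. The sensitive groups are the aryl sulfate (acid-labile, and incompatible with Lewis-acidic deprotection), the flavanone (base) and seven phenolic oxygens, of which exactly one is sulfated. The synthesis is hard because the C3–C8'' bond joins a tertiary sp3 carbon to an arene carbon flanked by O7'' and O1'', because C2 must survive, and because O7'' must be distinguished from six other phenols. The strategy rests on C8'' being a carbon of the phloroglucinol-derived ring of the flavone that can carry a carbonyl carbon: if C3 is that carbonyl carbon, ring C can be closed last by bonding C3 to C4, the formyl carbon on ring A, used as an acyl anion equivalent.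

## Retrosynthetic reasoning

**21 to 19.** The last bonds cut are the six benzylic C–O bonds (21 ⇒ 20) and the S–O7'' bond (20 ⇒ 19). Hydrogenolysis is the one global deprotection that leaves an aryl sulfate, the flavone double bond and the flavanone intact, so every phenol other than O7'' is carried as a benzyl ether. Sulfation then meets a single free phenol in 19 and needs no selectivity.

**19 to 18.** O7'' needs a group that comes off beside benzyl ethers and without base. A methoxymethyl acetal (18) is chosen, cleaved by dilute acid, which flavanone and benzyl ethers tolerate. An allyl ether would serve at this point, but the route to the ketone passes through two zerovalent palladium steps in which the allyl ether of so acidic a phenol would be ionised.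

**18 to 17.** The C3–H bond is exchanged for a C3–OH bond. This costs one step, but it makes C3 the carbinol carbon of an α-ketol, which is what an acyloin-type ring closure delivers. In the forward sense a one-electron reductant removes the hydroxyl through the C3–C4 enolate, and C3 then settles under thermodynamic control with the two aryl groups trans. Only C2 has to be carried over from the closure.

**17 to 16 (key disconnection).** Ring C is opened at C3–C4. A cut at C3–C8'' would require arylation of a hindered flavanone enolate next to the fragile C2. A cut at O1–C2 alone would lead to an α-aryl chalcone whose cyclisation offers no handle for absolute control. The C3–C4 cut makes C3 a ketone carbon already bonded to C8'' and makes C4 the formyl carbon of a salicylaldehyde ether, 16. The forward reaction must invert the polarity of the formyl carbon, add it to a di-ortho-substituted aryl ketone, and select one configuration at C2 from a precursor in which C2 is racemic and acidic. A chiral triazolylidene carbene is meant to do all three.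

**16 to 13 and 15.** The O1–C2 ether bond, α to the ketone, is cut to the phenol 15 and the α-bromo ketone 13. The forward SN2 reaction is fast because C2 is benzylic and α to a carbonyl. 15 comes from 14 by benzylation of the two hydroxyls not held by the formyl group.

**13 to 12 to 10 and 11.** The C2–Br bond leads back to the benzyl ketone 12. The C2–C1' bond of 12 is cut to the methyl ketone 10 and the aryl bromide 11 (palladium-catalysed α-arylation). Bringing ring B in this late keeps the arylacetyl methylene out of the molecule until the flavone is complete; earlier it would compete with the acetyl group in the condensation that builds the pyranone.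

**10 to 8 to 7.** The C8''–C3 bond is cut to the 8''-iodide 8 and an acetyl anion equivalent (cross-coupling of a 1-alkoxyvinyl tin reagent). A Lewis-acid-mediated acyl shift from O7'' to C8'', or a direct Friedel–Crafts acylation, would make the same bond. Neither spares aryl benzyl ethers, and the benzo ring of a flavone is a much poorer nucleophile than phloroglucinol itself. The iodide keeps the idea (C3 sits on C8'' as a carbonyl carbon from the start) and makes it compatible with the protecting groups. 8 comes from 7 by electrophilic iodination, for which C8'' is the favoured position in 5,7-dialkoxyflavones.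

**7 to 5.** The two oxygens on the flavone benzo ring are told apart by hydrogen bonding. In 5 the 7''-hydroxyl is free and acidic and takes the acetal first (6); the chelated 5''-hydroxyl is benzylated afterwards (7).

**5 to 3 and 2.** The pyranone is cut at O1''–C2'' and C3''–C2'' to the acetophenone 3 and the aroyl chloride 2 (from acid 1). C-acylation of the polyanion of 3 and acid-catalysed cyclodehydration build the flavone without any protection of 3.

## Alternatives that were turned down

**Alternative 1:** Ring A is removed as an aryne (cuts at O1–C8a and C4–C4a), leaving a C2–C3–C4 chain whose two stereocentres come from an auxiliary-controlled anti aldol reaction of an acyl thiazolidinethione. In the forward key step fluoride would release the C2 alkoxide and the aryne together; O-arylation and attack of the resulting aryl anion on the acyl auxiliary would close ring C and give A1 directly at the flavanone oxidation level.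
- *For it:* both stereocentres and their trans relationship are fixed by a well-understood auxiliary before the ring exists; no deoxygenation is needed afterwards; the benzyloxy group next to the aryne bond should steer the alkoxide to the distal carbon, which is the correct one (C8a).
- *Against it:* the free β-alkoxide of an α-aryl acyl derivative is set up for retro-aldol cleavage. C3–H, benzylic and α to the thioimide, is very acidic under the basic fluoride conditions, so the C3 configuration bought with the auxiliary is at risk. The aldol component is a flavon-8-ylacetyl unit whose preparation is no shorter than that of the C8'' ketone. Two consecutive intermolecular and intramolecular captures by a hindered secondary alkoxide have to beat every other nucleophile present.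
- *Comparison:* on stereocontrol this alternative is stronger. The chosen route offers instead a ring closure with direct precedent on the same tether, a precursor (16) whose stereocentre need not be preserved, and a C3 centre that is corrected thermodynamically. The step count is similar.

**Alternative 2:** The target is read as the product of a 1,2-aryl shift (cuts at C3–C8'' and O1–C2). The flavonyl group starts on C2 of a 3,3-diarylpropan-1-one; an aryl iodine reagent (trivalent iodine) activates C3, the flavonyl group migrates from C2 to C3, and the ring-A oxygen, present as a methoxymethyl ether, captures the benzylic cation at C2 to give A2.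
- *For it:* it is the shortest plan. The crowded C3–C8'' bond forms intramolecularly by migration. The precursor is available by conjugate arylation of a chalcone. The flavanone oxidation level is reached directly.
- *Against it:* the only pre-existing stereocentre is the migration origin and becomes cationic, so the absolute configuration of C2 has no dependable control element. C3 is activated as an α-iodanyl ketone of uncontrolled configuration. The outcome depends on relative migratory aptitudes (ring B must be deactivated as an acetate) and on the iodane not oxidising the electron-rich rings or simply α-oxygenating the ketone. The flavone benzo ring, bearing the pyranone carbonyl, is not an especially good migrating group.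
- *Comparison:* this alternative is stronger in step economy. The chosen route offers a defined source of absolute configuration at C2 and a closure whose chemoselectivity does not rest on a competition between two aryl groups.

**Alternative 3:** C3 is activated as the α-carbon of a lactone that ties it to O7'' (cuts at O1–C2 and C3–C4). The ring-A salicylaldehyde of the chosen route (15) and a flavone-fused (E)-benzylidene lactone would undergo an oxa-Michael/aldol domino reaction under a cinchona-derived squaramide to give the spiro-lactone A3. Oxidation at C4, lactone opening and decarboxylation would follow.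
- *For it:* asymmetric oxa-Michael/aldol domino reactions of salicylaldehydes have broad precedent. The lactone carbonyl also protects O7'', so its removal frees exactly the phenol to be sulfated. C3 is again settled thermodynamically.
- *Against it:* one carbon is introduced only to be discarded, and the C8'' substituent must first be homologated to an acetic acid. The acceptor carries an electron-rich β-aryl group and gives a spiro quaternary centre beside a di-ortho-substituted arene, so the oxa-Michael addition of a chelated phenol is slow and reversible, and C2 is set in a reversible step. Hydroxide opening of the lactone next to a β-aryloxy ketone invites ring opening of the flavanone.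
- *Comparison:* this alternative is stronger in precedent for the enantioselective event and in the way O7'' is differentiated. The chosen route offers a shorter path to the cyclisation precursor, no sacrificial carbon, and a C3–C8'' bond that needs no further change after the closure.

Key step: step 11

Remark on the chemistry: compounds 20 and 21 are written as the free aryl hydrogen sulfate, as the target is drawn; 20 would be handled as its sodium salt and the acid form set free at the end on a sulfonic acid resin at 0 °C.

Position numbers without primes refer to the flavanone (rings A, B, C), double-primed numbers to the chromenone of the flavone, triple-primed numbers to its catechol ring.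

## Route

Step 1
Reactants: 1 3,4-bis(benzyloxy)benzoic acid
Product: 2 3,4-bis(benzyloxy)benzoyl chloride
Conditions: (COCl)2, DMF (cat.), CH2Cl2, 0 °C → rt; evaporate
Reagents that add atoms: oxalyl chloride, O=C(Cl)C(Cl)=O
Why: Acid chloride formation through the chloroiminium ion from DMF; benzyl ethers are inert and the gaseous by-products leave a reagent fit for direct use.

Step 2
Reactants: 3 2,4,6-trihydroxyacetophenone (dried); 2 3,4-bis(benzyloxy)benzoyl chloride
Product: 5 2-[3,4-bis(benzyloxy)phenyl]-5,7-dihydroxy-4H-chromen-4-one, via β-diketone 4 (not isolated)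
Conditions: LiN(SiMe3)2 (5 equiv), THF, −78 °C; 2, −78 °C → rt; aq. HCl; then AcOH, H2SO4 (0.5 %), 90 °C
Reagents that add atoms: none
Why: Excess amide base converts 3 into its phenoxide enolate polyanion, whose enolate carbon is acylated by 2 (Claisen-type C-acylation, the polyanion variant of the Baker–Venkataraman route); acid then closes the pyranone by addition of an ortho hydroxyl to the aryl ketone and loss of water. Aryl benzyl ethers should withstand the short exposure to dilute H2SO4 in AcOH.

Step 3
Reactants: 5 2-[3,4-bis(benzyloxy)phenyl]-5,7-dihydroxy-4H-chromen-4-one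
Product: 6 2-[3,4-bis(benzyloxy)phenyl]-5-hydroxy-7-(methoxymethoxy)-4H-chromen-4-one
Conditions: MeOCH2Cl (1.1 equiv), i-Pr2NEt, DMF/CH2Cl2, 0 °C → rt
Reagents that add atoms: chloromethyl methyl ether, COCCl
Why: Williamson-type alkylation with a weak base reaches only O7''–H, the acidic, non-chelated phenol; O5''–H is held in a hydrogen bond to the C4'' carbonyl and stays free.

Step 4
Reactants: 6 2-[3,4-bis(benzyloxy)phenyl]-5-hydroxy-7-(methoxymethoxy)-4H-chromen-4-one
Product: 7 5-(benzyloxy)-2-[3,4-bis(benzyloxy)phenyl]-7-(methoxymethoxy)-4H-chromen-4-one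
Conditions: BnBr, K2CO3, Bu4NI (cat.), DMF, 70 °C
Reagents that add atoms: benzyl bromide, BrCc1ccccc1
Why: Williamson ether synthesis under forcing conditions alkylates the chelated 5''-hydroxyl; the acetal on O7'' is stable to base.

Step 5
Reactants: 7 5-(benzyloxy)-2-[3,4-bis(benzyloxy)phenyl]-7-(methoxymethoxy)-4H-chromen-4-one
Product: 8 5-(benzyloxy)-2-[3,4-bis(benzyloxy)phenyl]-8-iodo-7-(methoxymethoxy)-4H-chromen-4-one
Conditions: NIS (1.15 equiv), DMF, 45 °C, dark
Reagents that add atoms: N-iodosuccinimide, O=C1CCC(=O)N1I
Why: Electrophilic aromatic iodination; in 5,7-dialkoxyflavones the 5-alkoxy group turns its alkyl group away from the peri carbonyl and shields C6'', so substitution should go to C8'', activated by O7'' (ortho) and O5'' (para), while the catechol ring is deactivated by conjugation with the pyranone. Neutral conditions spare the acetal.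

Step 6
Reactants: 8 5-(benzyloxy)-2-[3,4-bis(benzyloxy)phenyl]-8-iodo-7-(methoxymethoxy)-4H-chromen-4-one
Product: 10 8-acetyl-5-(benzyloxy)-2-[3,4-bis(benzyloxy)phenyl]-7-(methoxymethoxy)-4H-chromen-4-one, via enol ether 9 (not isolated)
Conditions: CH2=C(OEt)SnBu3, PdCl2(PPh3)2 (5 mol %), CuI (10 mol %), dioxane, 95 °C; then 0.5 M HCl, THF, 0 °C, 15 min
Reagents that add atoms: tributyl(1-ethoxyvinyl)stannane, CCOC(=C)[Sn](CCCC)(CCCC)CCCC; water, O
Why: Stille coupling of the hindered aryl iodide with an acetyl anion equivalent, CuI speeding transmetallation; brief cold acid hydrolyses enol ether 9 to the methyl ketone before the acetal on O7'' is touched. The future C3 is thus placed on C8'' as a carbonyl carbon without any Lewis acid.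

Step 7
Reactants: 10 8-acetyl-5-(benzyloxy)-2-[3,4-bis(benzyloxy)phenyl]-7-(methoxymethoxy)-4H-chromen-4-one; 11 1-(benzyloxy)-4-bromobenzene
Product: 12 5-(benzyloxy)-8-{[4-(benzyloxy)phenyl]acetyl}-2-[3,4-bis(benzyloxy)phenyl]-7-(methoxymethoxy)-4H-chromen-4-one
Conditions: Pd2(dba)3 (2.5 mol %), Xantphos (6 mol %), K3PO4 (2.5 equiv), toluene, 90 °C
Reagents that add atoms: none
Why: Palladium-catalysed α-arylation of an aryl methyl ketone with a wide-bite-angle phosphine and the mild base K3PO4; monoarylation is favoured because the product enolate is stabilised and hindered. The flavone has no enolisable position and no allyl group is present to intercept zerovalent palladium.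

Step 8
Reactants: 12 5-(benzyloxy)-8-{[4-(benzyloxy)phenyl]acetyl}-2-[3,4-bis(benzyloxy)phenyl]-7-(methoxymethoxy)-4H-chromen-4-one
Product: 13 5-(benzyloxy)-8-{bromo[4-(benzyloxy)phenyl]acetyl}-2-[3,4-bis(benzyloxy)phenyl]-7-(methoxymethoxy)-4H-chromen-4-one (racemic)
Conditions: LiN(SiMe3)2 (1.1 equiv), THF, −78 °C; NBS (1.1 equiv), −78 °C; aq. NH4Cl
Reagents that add atoms: N-bromosuccinimide, O=C1CCC(=O)N1Br
Why: The benzylic ketone is deprotonated cleanly at −78 °C and the enolate is brominated by NBS faster than any ring position (enolate α-halogenation); basic conditions avoid HBr, which would cleave the acetal ortho to the ketone. The labile benzylic bromide is taken on crude.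

Step 9
Reactants: 14 2,4,6-trihydroxybenzaldehyde
Product: 15 2-hydroxy-4,6-bis(benzyloxy)benzaldehyde
Conditions: BnBr (2.1 equiv), K2CO3, DMF, 0 °C → rt
Reagents that add atoms: benzyl bromide, BrCc1ccccc1
Why: Williamson etherification; the para hydroxyl and one ortho hydroxyl react, and the second ortho hydroxyl stays free because it is hydrogen-bonded to the formyl group.

Step 10
Reactants: 13 5-(benzyloxy)-8-{bromo[4-(benzyloxy)phenyl]acetyl}-2-[3,4-bis(benzyloxy)phenyl]-7-(methoxymethoxy)-4H-chromen-4-one; 15 2-hydroxy-4,6-bis(benzyloxy)benzaldehyde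
Product: 16 2-{1-[4-(benzyloxy)phenyl]-2-[5-(benzyloxy)-2-(3,4-bis(benzyloxy)phenyl)-7-(methoxymethoxy)-4-oxo-4H-chromen-8-yl]-2-oxoethoxy}-4,6-bis(benzyloxy)benzaldehyde (racemic at C2)
Conditions: K2CO3 (1.5 equiv), acetone, 0 °C → rt
Reagents that add atoms: none
Why: SN2 displacement of the doubly activated (benzylic, α-keto) bromide by the phenoxide of 15 forms the O1–C2 bond; low temperature and a weak base limit the reversible aldol addition of the C2 enolate to the formyl group. The product is racemic at C2, which does not matter because C2 epimerises in the next step.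

Step 11
Reactants: 16 2-{1-[4-(benzyloxy)phenyl]-2-[5-(benzyloxy)-2-(3,4-bis(benzyloxy)phenyl)-7-(methoxymethoxy)-4-oxo-4H-chromen-8-yl]-2-oxoethoxy}-4,6-bis(benzyloxy)benzaldehyde
Product: 17 (2S,3R)-5,7-bis(benzyloxy)-2-[4-(benzyloxy)phenyl]-3-[5-(benzyloxy)-2-(3,4-bis(benzyloxy)phenyl)-7-(methoxymethoxy)-4-oxo-4H-chromen-8-yl]-3-hydroxychroman-4-one
Conditions: cis-2-(pentafluorophenyl)-5a,10b-dihydro-4H,6H-indeno[2,1-b][1,2,4]triazolo[4,3-d][1,4]oxazin-2-ium tetrafluoroborate (20 mol %, enantiomer matched to the required configuration of 17), DBU (40 mol %), 4 Å sieves, toluene, 25 °C, under argon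
Reagents that add atoms: none
Why: The carbene from the triazolium salt adds to the formyl carbon C4 and proton transfer gives the Breslow intermediate, whose nucleophilic C4 attacks the ketone carbon C3; collapse of the adduct releases the carbene and the α-ketol. The closest known reaction type is the carbene-catalysed intramolecular crossed aldehyde–ketone benzoin cyclisation of 2-(2-oxoalkoxy)benzaldehydes to 3-hydroxychroman-4-ones, including its enantioselective and dynamic kinetic variants. Ring C closes in the 6-exo-trig mode. At C3 the face of the ketone is chosen by the chiral carbene, whose aminoindane backbone blocks one face of the Breslow intermediate. At C2 the base interconverts the two epimers of 16 through the enolate of the C3 ketone, and the epimer that places the ring-B aryl group pseudo-equatorial and trans to the flavonyl group in the chair-like transition state should cyclise faster, so both epimers are funnelled to (2S,3R)-17. The step needs C2 epimerisation to outrun ring closure, which the triply activated C2–H (α-keto, α-aryl, α-aryloxy) secures, and it needs only the aldehyde to form a Breslow intermediate; the crowded 2,6-dioxygenated aldehyde is slow in intermolecular benzoin reaction. Aldol addition of the C2 enolate to the formyl group is reversible and gives a strained quaternary centre, whereas 17 can no longer enolise at C2, so material should drain to 17. The sense of induction is to be established in the first run; both antipodes of the salt are commercial and the one that leads to 17 is used.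

Step 12
Reactants: 17 (2S,3R)-5,7-bis(benzyloxy)-2-[4-(benzyloxy)phenyl]-3-[5-(benzyloxy)-2-(3,4-bis(benzyloxy)phenyl)-7-(methoxymethoxy)-4-oxo-4H-chromen-8-yl]-3-hydroxychroman-4-one
Product: 18 (2R,3S)-5,7-bis(benzyloxy)-2-[4-(benzyloxy)phenyl]-3-[5-(benzyloxy)-2-(3,4-bis(benzyloxy)phenyl)-7-(methoxymethoxy)-4-oxo-4H-chromen-8-yl]chroman-4-one (2,3-trans)
Conditions: SmI2 (3 equiv, 0.1 M in THF), MeOH (10 equiv), THF, −78 °C; aq. NH4Cl
Reagents that add atoms: none
Why: Divalent samarium reduces the α-ketol through the chelated C4 ketyl; a second electron expels the C3 hydroxyl and gives the C3–C4 enolate, which MeOH protonates at −78 °C before it can expel the O1 aryloxide (known reductive cleavage of α-hetero-substituted ketones). C3 is then under thermodynamic control, the diequatorial trans isomer being favoured, and any cis epimer converges under the acid of step 13. C2 is untouched; its descriptor changes from S to R only because C3 loses its oxygen.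

Step 13
Reactants: 18 (2R,3S)-5,7-bis(benzyloxy)-2-[4-(benzyloxy)phenyl]-3-[5-(benzyloxy)-2-(3,4-bis(benzyloxy)phenyl)-7-(methoxymethoxy)-4-oxo-4H-chromen-8-yl]chroman-4-one
Product: 19 (2R,3S)-5,7-bis(benzyloxy)-2-[4-(benzyloxy)phenyl]-3-[5-(benzyloxy)-2-(3,4-bis(benzyloxy)phenyl)-7-hydroxy-4-oxo-4H-chromen-8-yl]chroman-4-one
Conditions: HCl (2 M in MeOH), THF, 45 °C
Reagents that add atoms: none
Why: Acid-catalysed acetal cleavage in MeOH frees O7''–H alone; benzyl ethers and the flavanone are stable, and acid-catalysed enolisation brings any cis C3 epimer to trans without opening ring C.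

Step 14
Reactants: 19 (2R,3S)-5,7-bis(benzyloxy)-2-[4-(benzyloxy)phenyl]-3-[5-(benzyloxy)-2-(3,4-bis(benzyloxy)phenyl)-7-hydroxy-4-oxo-4H-chromen-8-yl]chroman-4-one
Product: 20 (2R,3S)-5,7-bis(benzyloxy)-2-[4-(benzyloxy)phenyl]-3-[5-(benzyloxy)-2-(3,4-bis(benzyloxy)phenyl)-4-oxo-7-(sulfooxy)-4H-chromen-8-yl]chroman-4-one
Conditions: SO3·pyridine (6 equiv), pyridine, 45 °C
Reagents that add atoms: sulfur trioxide–pyridine complex, O=S(=O)([O-])[n+]1ccccc1
Why: O-Sulfation of the only free phenol by the sulfur trioxide–amine complex; excess reagent and gentle warming answer the hindrance from the neighbouring C8'' substituent.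

Step 15
Reactants: 20 (2R,3S)-5,7-bis(benzyloxy)-2-[4-(benzyloxy)phenyl]-3-[5-(benzyloxy)-2-(3,4-bis(benzyloxy)phenyl)-4-oxo-7-(sulfooxy)-4H-chromen-8-yl]chroman-4-one
Product: 21 (2R,3S)-3-[2-(3,4-dihydroxyphenyl)-5-hydroxy-4-oxo-7-(sulfooxy)-4H-chromen-8-yl]-5,7-dihydroxy-2-(4-hydroxyphenyl)chroman-4-one (CNP0314990.1)
Conditions: H2 (1 atm), Pd/C (10 %), THF/MeOH, rt
Reagents that add atoms: none
Why: Hydrogenolysis of the six aryl benzyl ethers over palladium on carbon; the aryl sulfate (run as its salt), the flavone double bond and the electron-rich C4 ketone should not be reduced at 1 atm and room temperature, and neither stereocentre is touched.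

## Compound list

1 | 3,4-bis(benzyloxy)benzoic acid | O=C(O)c1ccc(OCc2ccccc2)c(OCc2ccccc2)c1 | starting material
2 | 3,4-bis(benzyloxy)benzoyl chloride | O=C(Cl)c1ccc(OCc2ccccc2)c(OCc2ccccc2)c1 | intermediate
3 | 2,4,6-trihydroxyacetophenone | CC(=O)c1c(O)cc(O)cc1O | starting material
4 | 1-[3,4-bis(benzyloxy)phenyl]-3-(2,4,6-trihydroxyphenyl)propane-1,3-dione | O=C(CC(=O)c1c(O)cc(O)cc1O)c1ccc(OCc2ccccc2)c(OCc2ccccc2)c1 | intermediate
5 | 2-[3,4-bis(benzyloxy)phenyl]-5,7-dihydroxy-4H-chromen-4-one | O=c1cc(-c2ccc(OCc3ccccc3)c(OCc3ccccc3)c2)oc2cc(O)cc(O)c12 | intermediate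
6 | 2-[3,4-bis(benzyloxy)phenyl]-5-hydroxy-7-(methoxymethoxy)-4H-chromen-4-one | O=c1cc(-c2ccc(OCc3ccccc3)c(OCc3ccccc3)c2)oc2cc(OCOC)cc(O)c12 | intermediate
7 | 5-(benzyloxy)-2-[3,4-bis(benzyloxy)phenyl]-7-(methoxymethoxy)-4H-chromen-4-one | O=c1cc(-c2ccc(OCc3ccccc3)c(OCc3ccccc3)c2)oc2cc(OCOC)cc(OCc3ccccc3)c12 | intermediate
8 | 5-(benzyloxy)-2-[3,4-bis(benzyloxy)phenyl]-8-iodo-7-(methoxymethoxy)-4H-chromen-4-one | O=c1cc(-c2ccc(OCc3ccccc3)c(OCc3ccccc3)c2)oc2c(I)c(OCOC)cc(OCc3ccccc3)c12 | intermediate
9 | 5-(benzyloxy)-2-[3,4-bis(benzyloxy)phenyl]-8-(1-ethoxyvinyl)-7-(methoxymethoxy)-4H-chromen-4-one | O=c1cc(-c2ccc(OCc3ccccc3)c(OCc3ccccc3)c2)oc2c(C(=C)OCC)c(OCOC)cc(OCc3ccccc3)c12 | intermediate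
10 | 8-acetyl-5-(benzyloxy)-2-[3,4-bis(benzyloxy)phenyl]-7-(methoxymethoxy)-4H-chromen-4-one | O=c1cc(-c2ccc(OCc3ccccc3)c(OCc3ccccc3)c2)oc2c(C(C)=O)c(OCOC)cc(OCc3ccccc3)c12 | intermediate
11 | 1-(benzyloxy)-4-bromobenzene | Brc1ccc(OCc2ccccc2)cc1 | starting material
12 | 5-(benzyloxy)-8-{[4-(benzyloxy)phenyl]acetyl}-2-[3,4-bis(benzyloxy)phenyl]-7-(methoxymethoxy)-4H-chromen-4-one | O=c1cc(-c2ccc(OCc3ccccc3)c(OCc3ccccc3)c2)oc2c(C(=O)Cc3ccc(OCc4ccccc4)cc3)c(OCOC)cc(OCc3ccccc3)c12 | intermediate
13 | 5-(benzyloxy)-8-{bromo[4-(benzyloxy)phenyl]acetyl}-2-[3,4-bis(benzyloxy)phenyl]-7-(methoxymethoxy)-4H-chromen-4-one (racemic) | O=c1cc(-c2ccc(OCc3ccccc3)c(OCc3ccccc3)c2)oc2c(C(=O)C(Br)c3ccc(OCc4ccccc4)cc3)c(OCOC)cc(OCc3ccccc3)c12 | intermediate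
14 | 2,4,6-trihydroxybenzaldehyde | O=Cc1c(O)cc(O)cc1O | starting material
15 | 2-hydroxy-4,6-bis(benzyloxy)benzaldehyde | O=Cc1c(O)cc(OCc2ccccc2)cc1OCc1ccccc1 | intermediate
16 | 2-{1-[4-(benzyloxy)phenyl]-2-[5-(benzyloxy)-2-(3,4-bis(benzyloxy)phenyl)-7-(methoxymethoxy)-4-oxo-4H-chromen-8-yl]-2-oxoethoxy}-4,6-bis(benzyloxy)benzaldehyde (racemic at C2) | O=Cc1c(OC(c2ccc(OCc3ccccc3)cc2)C(=O)c2c(OCOC)cc(OCc3ccccc3)c3c(=O)cc(-c4ccc(OCc5ccccc5)c(OCc5ccccc5)c4)oc23)cc(OCc2ccccc2)cc1OCc1ccccc1 | intermediate
17 | (2S,3R)-5,7-bis(benzyloxy)-2-[4-(benzyloxy)phenyl]-3-[5-(benzyloxy)-2-(3,4-bis(benzyloxy)phenyl)-7-(methoxymethoxy)-4-oxo-4H-chromen-8-yl]-3-hydroxychroman-4-one | O=C1c2c(OCc3ccccc3)cc(OCc3ccccc3)cc2O[C@@H](c2ccc(OCc3ccccc3)cc2)[C@]1(O)c1c(OCOC)cc(OCc3ccccc3)c2c(=O)cc(-c3ccc(OCc4ccccc4)c(OCc4ccccc4)c3)oc12 | intermediate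
18 | (2R,3S)-5,7-bis(benzyloxy)-2-[4-(benzyloxy)phenyl]-3-[5-(benzyloxy)-2-(3,4-bis(benzyloxy)phenyl)-7-(methoxymethoxy)-4-oxo-4H-chromen-8-yl]chroman-4-one | O=C1c2c(OCc3ccccc3)cc(OCc3ccccc3)cc2O[C@@H](c2ccc(OCc3ccccc3)cc2)[C@@H]1c1c(OCOC)cc(OCc3ccccc3)c2c(=O)cc(-c3ccc(OCc4ccccc4)c(OCc4ccccc4)c3)oc12 | intermediate
19 | (2R,3S)-5,7-bis(benzyloxy)-2-[4-(benzyloxy)phenyl]-3-[5-(benzyloxy)-2-(3,4-bis(benzyloxy)phenyl)-7-hydroxy-4-oxo-4H-chromen-8-yl]chroman-4-one | O=C1c2c(OCc3ccccc3)cc(OCc3ccccc3)cc2O[C@@H](c2ccc(OCc3ccccc3)cc2)[C@@H]1c1c(O)cc(OCc3ccccc3)c2c(=O)cc(-c3ccc(OCc4ccccc4)c(OCc4ccccc4)c3)oc12 | intermediate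
20 | (2R,3S)-5,7-bis(benzyloxy)-2-[4-(benzyloxy)phenyl]-3-[5-(benzyloxy)-2-(3,4-bis(benzyloxy)phenyl)-4-oxo-7-(sulfooxy)-4H-chromen-8-yl]chroman-4-one | O=C1c2c(OCc3ccccc3)cc(OCc3ccccc3)cc2O[C@@H](c2ccc(OCc3ccccc3)cc2)[C@@H]1c1c(OS(=O)(=O)O)cc(OCc3ccccc3)c2c(=O)cc(-c3ccc(OCc4ccccc4)c(OCc4ccccc4)c3)oc12 | intermediate
21 | (2R,3S)-3-[2-(3,4-dihydroxyphenyl)-5-hydroxy-4-oxo-7-(sulfooxy)-4H-chromen-8-yl]-5,7-dihydroxy-2-(4-hydroxyphenyl)chroman-4-one | O=C1c2c(O)cc(O)cc2O[C@@H](c2ccc(O)cc2)[C@@H]1c1c(OS(=O)(=O)O)cc(O)c2c(=O)cc(-c3ccc(O)c(O)c3)oc12 | target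

## Step count and risk

Total step count: 15. Longest linear sequence: 14 steps (steps 1–8 and 10–15); step 9 is a one-step side branch.

**Key step (step 11).** Two processes may fail. Addition of the acyl anion equivalent to the di-ortho-substituted ketone may be slow, so that reversible aldol closure and oxidation of the aldehyde take over. Alternatively, equilibration at C2 may be incomplete or the two C2 epimers may be poorly discriminated, which shows up as low enantiopurity once C3 is erased. The fallback gives up catalyst control and dynamic resolution. It sets out from 16, which is cyclised with an achiral carbene (from 2-mesityl-6,7-dihydro-5H-pyrrolo[2,1-c][1,2,4]triazol-2-ium chloride and DBU). The racemic ketol, that is 17 together with the mirror-image ketol F1, is separated by preparative chromatography on a chiral stationary phase (amylose tris(3,5-dimethylphenylcarbamate)). A minor diastereomer at C3 need not be removed, since C3 is erased in step 12. The route is rejoined at 17.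

**Deoxygenation (step 12).** Electron transfer may go to the flavone carbonyl instead of the hindered, electron-rich C4 ketone. The samarium enolate may expel the O1 aryloxide, opening ring C and losing C2. The free tertiary hydroxyl may leave too slowly. The fallback is a radical deoxygenation. From 17, acylation with methyl chlorooxalate (pyridine, DMAP, CH2Cl2) gives the methyl oxalate F2. Bu3SnH with AIBN in toluene at 100 °C cleaves the C3–O bond by homolysis, and the stabilised C3 radical takes up hydrogen. Brief acid equilibration brings C3 to trans, and the route is rejoined at 18.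

**Ketone arylation (step 7).** The hindered enolate of 10 may be slow in the transmetallation step, or the base may attack the pyranone at C2'' at 90 °C. The fallback forms the same ketone from the other side and also bypasses step 6. 4-(Benzyloxy)phenylacetic acid F3 is converted with (COCl)2 into 4-(benzyloxy)phenylacetyl chloride F4. From 8, insertion of Zn (LiCl, THF, 40 °C) gives the arylzinc iodide F5, which is acylated by F4 under Pd(PPh3)4 catalysis (Negishi acylation). The route is rejoined at 12.

**Ether formation (step 10, with step 8).** The benzylic α-bromo ketone may solvolyse or decompose before it is alkylated. Under carbonate the product may close by aldol addition of C2 to the formyl group, the entry to a benzofuran skeleton. The fallback is base-free and sets out from 12. Diazo transfer (4-acetamidobenzenesulfonyl azide, DBU, MeCN) gives the α-diazo ketone F6. Rh2(OAc)4-catalysed O–H insertion of its carbene into the phenol 15 forms the O1–C2 bond. The route is rejoined at 16.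

**Sulfation (step 14).** The phenol is hindered by the C8'' substituent, so sulfation may be slow, and the polar sulfate may be lost on purification or during an acidic hydrogenolysis. The fallback uses a masked sulfate and sets out from 19. 2,2,2-Trichloroethyl chlorosulfate (Et3N, DMAP, THF) gives the neutral, chromatographable 2,2,2-trichloroethyl sulfate diester F7. Transfer hydrogenolysis (Pd/C, HCO2NH4, MeOH/THF) removes the trichloroethyl group and the six benzyl groups together. After acidification on the resin the route is rejoined at 21.

## Further compounds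

F1 | step 11 | (2R,3S)-5,7-bis(benzyloxy)-2-[4-(benzyloxy)phenyl]-3-[5-(benzyloxy)-2-(3,4-bis(benzyloxy)phenyl)-7-(methoxymethoxy)-4-oxo-4H-chromen-8-yl]-3-hydroxychroman-4-one (enantiomer of 17) | O=C1c2c(OCc3ccccc3)cc(OCc3ccccc3)cc2O[C@H](c2ccc(OCc3ccccc3)cc2)[C@@]1(O)c1c(OCOC)cc(OCc3ccccc3)c2c(=O)cc(-c3ccc(OCc4ccccc4)c(OCc4ccccc4)c3)oc12
F2 | step 12 | (2S,3R)-5,7-bis(benzyloxy)-2-[4-(benzyloxy)phenyl]-3-[5-(benzyloxy)-2-(3,4-bis(benzyloxy)phenyl)-7-(methoxymethoxy)-4-oxo-4H-chromen-8-yl]-4-oxochroman-3-yl methyl oxalate | O=C1c2c(OCc3ccccc3)cc(OCc3ccccc3)cc2O[C@@H](c2ccc(OCc3ccccc3)cc2)[C@]1(OC(=O)C(=O)OC)c1c(OCOC)cc(OCc3ccccc3)c2c(=O)cc(-c3ccc(OCc4ccccc4)c(OCc4ccccc4)c3)oc12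
F3 | step 7 | 4-(benzyloxy)phenylacetic acid | O=C(O)Cc1ccc(OCc2ccccc2)cc1
F4 | step 7 | 4-(benzyloxy)phenylacetyl chloride | O=C(Cl)Cc1ccc(OCc2ccccc2)cc1
F5 | step 7 | [5-(benzyloxy)-2-(3,4-bis(benzyloxy)phenyl)-7-(methoxymethoxy)-4-oxo-4H-chromen-8-yl]zinc iodide | O=c1cc(-c2ccc(OCc3ccccc3)c(OCc3ccccc3)c2)oc2c([Zn]I)c(OCOC)cc(OCc3ccccc3)c12
F6 | step 10 | 5-(benzyloxy)-8-{[4-(benzyloxy)phenyl](diazo)acetyl}-2-[3,4-bis(benzyloxy)phenyl]-7-(methoxymethoxy)-4H-chromen-4-one | O=c1cc(-c2ccc(OCc3ccccc3)c(OCc3ccccc3)c2)oc2c(C(=O)C(=[N+]=[N-])c3ccc(OCc4ccccc4)cc3)c(OCOC)cc(OCc3ccccc3)c12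
F7 | step 14 | (2R,3S)-hexabenzyl flavanone–flavone 7''-(2,2,2-trichloroethyl) sulfate (19 with O7''–SO2–OCH2CCl3) | O=C1c2c(OCc3ccccc3)cc(OCc3ccccc3)cc2O[C@@H](c2ccc(OCc3ccccc3)cc2)[C@@H]1c1c(OS(=O)(=O)OCC(Cl)(Cl)Cl)cc(OCc3ccccc3)c2c(=O)cc(-c3ccc(OCc4ccccc4)c(OCc4ccccc4)c3)oc12
A1 | alternative 1 | protected trans-flavanone–flavone with 7''-O-allyl group | O=C1c2c(OCc3ccccc3)cc(OCc3ccccc3)cc2O[C@@H](c2ccc(OCc3ccccc3)cc2)[C@@H]1c1c(OCC=C)cc(OCc5ccccc5)c2c(=O)cc(-c3ccc(OCc4ccccc4)c(OCc4ccccc4)c3)oc12
A2 | alternative 2 | protected trans-flavanone–flavone with 4'-acetate and 7''-triisopropylsilyl ether | O=C1c2c(OCc3ccccc3)cc(OCc3ccccc3)cc2O[C@@H](c2ccc(OC(C)=O)cc2)[C@@H]1c1c(O[Si](C(C)C)(C(C)C)C(C)C)cc(OCc5ccccc5)c2c(=O)cc(-c3ccc(OCc4ccccc4)c(OCc4ccccc4)c3)oc12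
A3 | alternative 3 | spiro-lactone flavan-4-ol (one diastereomer at C3 and C4) | O[C@H]1c2c(OCc3ccccc3)cc(OCc3ccccc3)cc2O[C@@H](c2ccc(OCc3ccccc3)cc2)[C@@]12C(=O)Oc1cc(OCc3ccccc3)c3c(=O)cc(-c4ccc(OCc5ccccc5)c(OCc5ccccc5)c4)oc3c12
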